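**Retrosynthetic overview** (core numbered as 1H-indene: C1 quaternary carbon with the side chain, C3=C3a, C4 CO2H, C5 CH2–oxabicycle, C7 OH, C7a angular methyl; ring A = cyclopentene, ring B = cyclohexadiene)
1. Target ⇐ 4-bromo-diene (Pd hydroxycarbonylation at C4; side-chain CH2OH → CO2H) ⇐ cis-fused 3a-hydroxy-7-ketone, whose C3a–OH first directs the C7 reduction and then leaves as C3=C3a.
2. Key disconnection: that hydroxy ketone ⇐ a cis-1,2-dialkenyl-cyclopent-3-ene-1,2-diol by dianionic oxy-Cope rearrangement (forms C1–C2) and transannular aldol (forms C3a–C7a); rings A and B close together from a nine-membered bis-enolate.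
3. Enabling feature: in ring B the C7 oxygen sits next to quaternary C7a and 1,3 to the sp2 ring-fusion carbon C3a, so C3=C3a is a dehydrated aldol and C3a/C7 can be joined into a cyclopentene-1,2-diol (C3a, C4, C5, C6, C7) carrying vinyl (C3=C2) on C3a and the (E)-tetrasubstituted alkenyl (C7a=C1) on C7; the alkene geometry becomes the C1/C7a quaternary pair.
4. The diol ⇐ a 2-bromo-3-alkylcyclopentenone (asymmetric α'-hydroxylation, vinyl addition, oxidation) + an (E)-alkenyl bromide (CBS reduction, Johnson–Claisen for the side-chain stereocentre, bromination/dehydrobromination).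
5. The bromoenone ⇐ oxabicyclic iodide (iodoetherification of a 4-methylidenecyclohexanol) + 3-bromocyclopentenone; ring order: oxabicycle, then the purchased cyclopentene, then rings A and B in the key step.

Key step: step 18

Assumption: 7,7-dimethyl-1,4-dioxaspiro[4.5]decan-8-one, 3-bromocyclopent-2-en-1-one and (E)-3-methylpent-3-en-2-one are taken as catalogue compounds (the first is otherwise one gem-dimethylation away from 1,4-cyclohexanedione monoethylene ketal).
Abbreviations: OBM = (3,3-dimethyl-7-oxabicyclo[2.2.1]heptan-1-yl)methyl, bridgehead descriptors given each time; TBS = tert-butyl(dimethyl)silyl; TES = triethylsilyl; TMS = trimethylsilyl.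

Step 1
Reactants: 1 7,7-dimethyl-1,4-dioxaspiro[4.5]decan-8-one
Product: 2 (8S)-7,7-dimethyl-1,4-dioxaspiro[4.5]decan-8-ol
Conditions: (R)-2-methyl-CBS-oxazaborolidine (10 mol%), BH3·SMe2, THF, 0 °C
Reagents that add atoms: none
Why: Corey–Bakshi–Shibata reduction in which the quaternary CMe2 flank acts as the large group, so the (R)-catalyst should give the (S)-carbinol that becomes the CH–O bridgehead of the oxabicycle.

Step 2
Reactants: 2 (8S)-7,7-dimethyl-1,4-dioxaspiro[4.5]decan-8-ol
Product: 3 (4S)-4-hydroxy-3,3-dimethylcyclohexan-1-one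
Conditions: 1 M HCl, THF, rt
Reagents that add atoms: water O
Why: Acid hydrolysis of the dioxolane, the hydroxyl being γ to the new carbonyl so that neither elimination nor epimerisation is possible.

Step 3
Reactants: 3 (4S)-4-hydroxy-3,3-dimethylcyclohexan-1-one
Product: 4 (1S)-2,2-dimethyl-4-methylidenecyclohexan-1-ol
Conditions: Ph3PCH3Br (2.5 equiv), KOtBu (2.4 equiv), THF, 0 °C → rt
Reagents that add atoms: methyltriphenylphosphonium bromide C[P+](c1ccccc1)(c1ccccc1)c1ccccc1.[Br-]
Why: Wittig methylenation of the unhindered ketone, with excess ylide tolerating the free hydroxyl.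

Step 4
Reactants: 4 (1S)-2,2-dimethyl-4-methylidenecyclohexan-1-ol
Product: 5 (1R,4S)-1-(iodomethyl)-3,3-dimethyl-7-oxabicyclo[2.2.1]heptane
Conditions: I2 (1.5 equiv), NaHCO3, MeCN, 0 °C → rt, dark
Reagents that add atoms: iodine II
Why: Iodoetherification in which the hydroxyl opens the iodonium ion at its tertiary carbon across a boat cyclohexane (5-exo-trig), so the single carbinol stereocentre fixes both bridgeheads.

Step 5
Reactants: 5 (1R,4S)-1-(iodomethyl)-3,3-dimethyl-7-oxabicyclo[2.2.1]heptane; 6 3-bromocyclopent-2-en-1-one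
Product: 7 3-[(1S,4S)-OBM]cyclopent-2-en-1-one
Conditions: NiBr2·DME (10 mol%), 4,4'-di-tert-butyl-2,2'-bipyridine (10 mol%), Mn powder (3 equiv), DMA, 40 °C
Reagents that add atoms: none
Why: Nickel-catalysed reductive cross-electrophile coupling of an alkenyl bromide with a primary alkyl iodide, in which the neopentyl-type radical from 5 is captured by the alkenylnickel species, avoiding both SN2 displacement at the hindered carbon and a β-alkoxy organometallic that would open the ether bridge.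

Step 6
Reactants: 7 3-[(1S,4S)-OBM]cyclopent-2-en-1-one
Product: 9 2-bromo-3-[(1R,4S)-OBM]cyclopent-2-en-1-one, via dibromoketone 8 (not isolated)
Conditions: Br2 (1.05 equiv), CH2Cl2, 0 °C; then Et3N (1.5 equiv), 0 °C → rt
Reagents that add atoms: bromine BrBr
Why: Bromine adds to the enone and triethylamine removes HBr through the α-hydrogen (addition–elimination α-bromination of a 3-alkylcycloalkenone).

Step 7
Reactants: 9 2-bromo-3-[(1R,4S)-OBM]cyclopent-2-en-1-one
Product: 11 cross-conjugated TBS dienol ether of 9, via lithium dienolate 10 (not isolated)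
Conditions: LiN(CHMe2)2 (1.1 equiv), THF, −78 °C; TBSOTf (1.15 equiv), −78 °C; cold NaHCO3 work-up, used at once
Reagents that add atoms: tert-butyldimethylsilyl trifluoromethanesulfonate CC(C)(C)[Si](C)(C)OS(=O)(=O)C(F)(F)F
Why: Kinetic deprotonation at the α'-methylene gives the cross-conjugated enolate, which is silylated on oxygen (silyl enol ether formation).

Step 8
Reactants: 11 cross-conjugated TBS dienol ether of 9
Product: 13 (5S)-2-bromo-5-hydroxy-3-[(1R,4S)-OBM]cyclopent-2-en-1-one, via silyloxy epoxide 12 (not isolated)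
Conditions: ent-Shi ketone (L-fructose-derived, 30 mol%), Oxone (2KHSO5·KHSO4·K2SO4), K2CO3, Bu4NHSO4 (cat.), MeCN/dimethoxymethane/aq. Na2B4O7–Na2EDTA buffer, −10 → 0 °C; then 1 M HCl, THF, 0 °C
Reagents that add atoms: potassium peroxymonosulfate [K+].[O-]S(=O)(=O)OO
Why: Shi asymmetric epoxidation (a catalytic Rubottom oxidation) in which the chiral dioxirane attacks the electron-rich silyl enol ether C=C rather than the bromoalkene through the spiro transition state, the L-fructose-derived ketone being chosen because that model places oxygen on the face leading to the (5S)-carbinol, and acid opens the silyloxy epoxide to the α'-hydroxy enone.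

Step 9
Reactants: 13 (5S)-2-bromo-5-hydroxy-3-[(1R,4S)-OBM]cyclopent-2-en-1-one
Product: 14 (1S,2S)-3-bromo-2-ethenyl-4-[(1R,4S)-OBM]cyclopent-3-ene-1,2-diol (cis-diol)
Conditions: CH2=CHMgBr (3.0 equiv), THF, −78 → −40 °C
Reagents that add atoms: vinylmagnesium bromide C=C[Mg]Br
Why: 1,2-Addition of the Grignard reagent to the α-bromo enone carbonyl anti to the neighbouring magnesium alkoxide (the usual sense for α-oxygenated cycloalkanones) should give the cis-diol and set the tertiary carbinol (S).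

Step 10
Reactants: 14 (1S,2S)-3-bromo-2-ethenyl-4-[(1R,4S)-OBM]cyclopent-3-ene-1,2-diol
Product: 15 (2S)-3-bromo-2-ethenyl-2-hydroxy-4-[(1R,4S)-OBM]cyclopent-3-en-1-one
Conditions: IBX (1.5 equiv), DMSO, rt
Reagents that add atoms: none
Why: IBX oxidises the secondary hydroxyl of the 1,2-diol to the α-ketol without glycol cleavage and leaves the tertiary allylic alcohol untouched.

Step 11
Reactants: 15 (2S)-3-bromo-2-ethenyl-2-hydroxy-4-[(1R,4S)-OBM]cyclopent-3-en-1-one
Product: 16 (2S)-3-bromo-2-ethenyl-4-[(1R,4S)-OBM]-2-[(trimethylsilyl)oxy]cyclopent-3-en-1-one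
Conditions: N-(trimethylsilyl)imidazole (1.5 equiv), CH2Cl2, rt
Reagents that add atoms: N-(trimethylsilyl)imidazole C[Si](C)(C)n1ccnc1
Why: Neutral silylation of the tertiary alcohol avoids enolisation of the ketone and installs a non-chelating polar α-substituent for the next addition.

Step 12
Reactants: 17 (3E)-3-methylpent-3-en-2-one
Product: 18 (2R,3E)-3-methylpent-3-en-2-ol
Conditions: (S)-2-methyl-CBS-oxazaborolidine (10 mol%), catecholborane (1.5 equiv), toluene, −78 °C
Reagents that add atoms: none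
Why: Corey–Bakshi–Shibata 1,2-reduction in which the alkenyl group is the large substituent, so the (S)-catalyst should give the (R)-allylic alcohol.

Step 13
Reactants: 18 (2R,3E)-3-methylpent-3-en-2-ol
Product: 20 ethyl (3R,4E)-3,4-dimethylhex-4-enoate, via ketene acetal 19 (not isolated)
Conditions: MeC(OEt)3 (5 equiv), EtCO2H (5 mol%), 140 °C, EtOH distilled off
Reagents that add atoms: triethyl orthoacetate CCOC(C)(OCC)OCC
Why: Johnson–Claisen rearrangement through a chair with the carbinol methyl equatorial, which transfers the (R)-carbinol configuration to the new (3R) methine and forms the (E)-trisubstituted alkene.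

Step 14
Reactants: 20 ethyl (3R,4E)-3,4-dimethylhex-4-enoate
Product: 21 (3R,4E)-3,4-dimethylhex-4-en-1-ol
Conditions: LiAlH4, Et2O, 0 °C
Reagents that add atoms: none
Why: Hydride reduction of the ester, the allylic stereocentre not being epimerisable under these conditions.

Step 15
Reactants: 21 (3R,4E)-3,4-dimethylhex-4-en-1-ol
Product: 22 TBS ether of 21
Conditions: TBSCl, imidazole, DMF, rt
Reagents that add atoms: tert-butyldimethylsilyl chloride CC(C)(C)[Si](C)(C)Cl
Why: Standard silylation of the primary alcohol, which masks the future carboxyl carbon through the organometallic steps.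

Step 16
Reactants: 22 TBS ether of 21
Product: 24 {[(3R,4E)-5-bromo-3,4-dimethylhex-4-en-1-yl]oxy}(tert-butyl)dimethylsilane, via dibromide 23 (not isolated)
Conditions: Br2 (1.0 equiv), CH2Cl2, −78 °C; then DBU (3 equiv), 0 °C → reflux
Reagents that add atoms: bromine BrBr
Why: Anti addition of bromine followed by anti-periplanar E2 loss of HBr (the hydrogen geminal to bromine and the tertiary bromide) replaces the vinylic hydrogen by bromine with inversion of the alkene geometry, which should give the (E)-bromide with bromine trans to the stereogenic carbon.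

Step 17
Reactants: 16 (2S)-3-bromo-2-ethenyl-4-[(1R,4S)-OBM]-2-[(trimethylsilyl)oxy]cyclopent-3-en-1-one; 24 (E)-alkenyl bromide
Product: 27 (1R,2S)-3-bromo-1-[(2E,4R)-6-(TBS-oxy)-3,4-dimethylhex-2-en-2-yl]-2-ethenyl-4-[(1R,4S)-OBM]cyclopent-3-ene-1,2-diol (cis-diol), via alkenyllithium 25 (not isolated), via trimethylsilyl ether 26 (not isolated)
Conditions: 24, t-BuLi (2.05 equiv), Et2O, −78 °C; then 16 premixed with LaCl3·2LiCl (1.1 equiv), THF, −78 → −40 °C; then K2CO3, MeOH, 0 °C
Reagents that add atoms: none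
Why: Bromine–lithium exchange with retention of alkene geometry and LaCl3·2LiCl-promoted 1,2-addition to the hindered, enolisable ketone anti to the trimethylsilyloxy group (Felkin–Anh, polar) should give the cis-1,2-dialkenyl adduct with the new tertiary carbinol (R), and methanolysis of the silyl ether then gives the cis-diol.

Step 18
Reactants: 27 cis-1,2-dialkenyl-cyclopent-3-ene-1,2-diol
Product: 30 (1S,3aS,7aS)-4-bromo-1-[(2R)-4-(TBS-oxy)butan-2-yl]-5-[(1R,4S)-OBM]-3a-hydroxy-1,7a-dimethyl-1,2,3,3a,6,7a-hexahydro-7H-inden-7-one, via nine-membered bis-enolate 28 (not isolated), via keto enolate 29 (not isolated)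
Conditions: KN(SiMe3)2 (2.4 equiv), 18-crown-6 (2.4 equiv), THF, −78 → 0 °C; MeOH (1.0 equiv), −78 → −20 °C; aq. NH4Cl
Reagents that add atoms: none
Why: Double deprotonation gives the cis-1,2-dialkenyl dialkoxide, whose 1,5-diene (C2=C3–C3a–C7–C7a=C1) undergoes a dianion-accelerated oxy-Cope [3,3] shift through the boat transition state that a cis-1,2-dialkenylcyclopentene uses to reach an all-cis nine-membered ring, forming C1–C2 and the bis-enolate 28; one equivalent of MeOH then protonates the unhindered C3 of the less substituted enolate, and the remaining tetrasubstituted C7/C7a enolate 29 adds across the ring to the C3a ketone, forming C3a–C7a. The closest known reaction type is the dianionic oxy-Cope/transannular aldol cascade of cis-1,2-dialkenylcyclobutene-1,2-diolates made from squarate esters, together with the thermal oxy-Cope/aldol sequence of 1,2-divinylcycloalkane-1,2-diols. The aldol bond closes ring A in a 5-(enolexo)-exo-trig mode and ring B in a 6-(enolendo)-exo-trig mode in the same event. C1 is controlled by the (S)-configured C3a carbinol, which fixes the face of the vinyl group, acting through the boat geometry on the (E)-alkene; C7a follows from the alkene geometry, because the shift is suprafacial and C3a stays over the enolate face it has just left, so that C2 and C3a add syn across the former C7a=C1 bond (methyl groups trans on ring A); the C3a hydroxyl comes out cis to the C7a methyl because C7a simply takes the place of C7 on C3a. The step needs aldol regioselectivity (C7a onto C3a, not C3 onto C7) and must avoid protonation at C7a, which is secured by the regiodefined, fully substituted and therefore slowly C-protonated C7/C7a enolate, by the unhindered C3 of the other enolate, and by the bromine on C4, which leaves no hydrogen on that side of C3a.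

Step 19
Reactants: 30 cis-fused 3a-hydroxy-7-ketone
Product: 31 (1S,3aS,7R,7aR)-4-bromo-1-[(2R)-4-(TBS-oxy)butan-2-yl]-5-[(1R,4S)-OBM]-1,7a-dimethyl-1,2,3,6,7,7a-hexahydro-3aH-indene-3a,7-diol
Conditions: Me4NBH(OAc)3 (5 equiv), MeCN/AcOH (1:1), −30 → 0 °C
Reagents that add atoms: none
Why: Evans–Saksena hydroxyl-directed reduction in which the borohydride bound to the C3a hydroxyl delivers hydride to C7 on the face of the angular methyl, which should give the 1,3-anti diol with the (7R) hydroxyl trans to that methyl.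

Step 20
Reactants: 31 anti-3a,7-diol
Product: 32 7-O-TES ether of 31
Conditions: TESCl (1.5 equiv), imidazole, DMF, 0 °C → rt
Reagents that add atoms: chlorotriethylsilane CC[Si](Cl)(CC)CC
Why: The secondary hydroxyl is silylated in preference to the tertiary allylic one on steric grounds.

Step 21
Reactants: 32 7-O-TES ether of 31
Product: 34 (1S,7R,7aS)-4-bromo-1-[(2R)-4-(TBS-oxy)butan-2-yl]-5-[(1R,4S)-OBM]-1,7a-dimethyl-7-(TES-oxy)-2,6,7,7a-tetrahydro-1H-indene, via sulfamate ester 33 (not isolated)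
Conditions: Burgess reagent (3 equiv), benzene, 50 °C
Reagents that add atoms: none
Why: Burgess dehydration by syn elimination of the tertiary allylic sulfamate, which can only involve a C3 hydrogen because C4 and C7a carry none, and so gives the conjugated bromodiene.

Step 22
Reactants: 34 4-bromo-diene
Product: 35 (1S,7R,7aS)-1-[(2R)-4-(TBS-oxy)butan-2-yl]-5-[(1S,4S)-OBM]-1,7a-dimethyl-7-(TES-oxy)-2,6,7,7a-tetrahydro-1H-indene-4-carboxylic acid
Conditions: Pd(OAc)2 (10 mol%), dppf (12 mol%), CO (1 atm), H2O (10 equiv), Et3N (3 equiv), DMF, 80 °C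
Reagents that add atoms: carbon monoxide [C-]#[O+]; water O
Why: Palladium-catalysed hydroxycarbonylation, in which oxidative addition of the dienyl bromide to zerovalent palladium, CO insertion and hydrolysis of the acylpalladium give the C4 carboxylic acid.

Step 23
Reactants: 35 bis-silylated diene acid
Product: 36 (1S,7R,7aS)-7-hydroxy-1-[(2R)-4-hydroxybutan-2-yl]-5-[(1S,4S)-OBM]-1,7a-dimethyl-2,6,7,7a-tetrahydro-1H-indene-4-carboxylic acid
Conditions: HF·pyridine, pyridine, THF, 0 °C → rt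
Reagents that add atoms: none
Why: Fluoride cleaves both silyl ethers while the ether bridge, the diene acid and the stereocentres are untouched.

Step 24
Reactants: 36 diol acid
Product: 38 (3R)-3-[(1S,7R,7aS)-4-carboxy-5-[(1S,4S)-OBM]-7-hydroxy-1,7a-dimethyl-2,6,7,7a-tetrahydro-1H-inden-1-yl]butanoic acid (CNP0085464.1), via aldehyde 37 (not isolated)
Conditions: TEMPO (20 mol%), PhI(OAc)2 (2.5 equiv), MeCN/H2O (1:1), rt
Reagents that add atoms: water O
Why: Oxoammonium (TEMPO) oxidation is selective for the primary alcohol over the hindered secondary C7 hydroxyl and carries the aldehyde through its hydrate to the acid, which completes the target.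

**Compound list**
1 | 7,7-dimethyl-1,4-dioxaspiro[4.5]decan-8-one | O=C1CCC2(CC1(C)C)OCCO2 | starting material
2 | (8S)-7,7-dimethyl-1,4-dioxaspiro[4.5]decan-8-ol | O[C@H]1CCC2(CC1(C)C)OCCO2 | intermediate
3 | (4S)-4-hydroxy-3,3-dimethylcyclohexan-1-one | O[C@H]1CCC(=O)CC1(C)C | intermediate
4 | (1S)-2,2-dimethyl-4-methylidenecyclohexan-1-ol | O[C@H]1CCC(=C)CC1(C)C | intermediate
5 | (1R,4S)-1-(iodomethyl)-3,3-dimethyl-7-oxabicyclo[2.2.1]heptane | IC[C@]12CC[C@H](O1)C(C)(C)C2 | intermediate
6 | 3-bromocyclopent-2-en-1-one | O=C1C=C(Br)CC1 | starting material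
7 | 3-[(1S,4S)-OBM]cyclopent-2-en-1-one | O=C1C=C(C[C@]23CC[C@H](O2)C(C)(C)C3)CC1 | intermediate
8 | trans-2,3-dibromo-3-[(1R,4S)-OBM]cyclopentan-1-one (both trans diastereomers; C2 and C3 left open) | O=C1C(Br)C(Br)(C[C@]23CC[C@H](O2)C(C)(C)C3)CC1 | intermediate
9 | 2-bromo-3-[(1R,4S)-OBM]cyclopent-2-en-1-one | O=C1C(Br)=C(C[C@]23CC[C@H](O2)C(C)(C)C3)CC1 | intermediate
10 | lithium 5-bromo-4-[(1R,4S)-OBM]cyclopenta-1,4-dien-1-olate | [Li+].[O-]C1=CCC(C[C@]23CC[C@H](O2)C(C)(C)C3)=C1Br | intermediate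
11 | tert-butyl{[5-bromo-4-[(1R,4S)-OBM]cyclopenta-1,4-dien-1-yl]oxy}dimethylsilane | CC(C)(C)[Si](C)(C)OC1=CCC(C[C@]23CC[C@H](O2)C(C)(C)C3)=C1Br | intermediate
12 | tert-butyl{[(1R,5S)-2-bromo-3-[(1R,4S)-OBM]-6-oxabicyclo[3.1.0]hex-2-en-1-yl]oxy}dimethylsilane | CC(C)(C)[Si](C)(C)O[C@]12O[C@H]1CC(C[C@]34CC[C@H](O3)C(C)(C)C4)=C2Br | intermediate
13 | (5S)-2-bromo-5-hydroxy-3-[(1R,4S)-OBM]cyclopent-2-en-1-one | O=C1C(Br)=C(C[C@]23CC[C@H](O2)C(C)(C)C3)C[C@@H]1O | intermediate
14 | (1S,2S)-3-bromo-2-ethenyl-4-[(1R,4S)-OBM]cyclopent-3-ene-1,2-diol (cis-diol) | O[C@]1(C=C)C(Br)=C(C[C@]23CC[C@H](O2)C(C)(C)C3)C[C@@H]1O | intermediate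
15 | (2S)-3-bromo-2-ethenyl-2-hydroxy-4-[(1R,4S)-OBM]cyclopent-3-en-1-one | O[C@]1(C=C)C(Br)=C(C[C@]23CC[C@H](O2)C(C)(C)C3)CC1=O | intermediate
16 | (2S)-3-bromo-2-ethenyl-4-[(1R,4S)-OBM]-2-[(trimethylsilyl)oxy]cyclopent-3-en-1-one | C[Si](C)(C)O[C@]1(C=C)C(Br)=C(C[C@]23CC[C@H](O2)C(C)(C)C3)CC1=O | intermediate
17 | (3E)-3-methylpent-3-en-2-one | CC(=O)/C(C)=C/C | starting material
18 | (2R,3E)-3-methylpent-3-en-2-ol | C[C@@H](O)/C(C)=C/C | intermediate
19 | (2R,3E)-2-[(1-ethoxyethenyl)oxy]-3-methylpent-3-ene | C=C(OCC)O[C@H](C)/C(C)=C/C | intermediate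
20 | ethyl (3R,4E)-3,4-dimethylhex-4-enoate | C[C@H](CC(=O)OCC)/C(C)=C/C | intermediate
21 | (3R,4E)-3,4-dimethylhex-4-en-1-ol | C[C@H](CCO)/C(C)=C/C | intermediate
22 | tert-butyl{[(3R,4E)-3,4-dimethylhex-4-en-1-yl]oxy}dimethylsilane | C[C@H](CCO[Si](C)(C)C(C)(C)C)/C(C)=C/C | intermediate
23 | tert-butyl{[(3R)-4,5-dibromo-3,4-dimethylhexyl]oxy}dimethylsilane (anti adduct, both face isomers; C4 and C5 left open) | C[C@H](CCO[Si](C)(C)C(C)(C)C)C(C)(Br)C(C)Br | intermediate
24 | {[(3R,4E)-5-bromo-3,4-dimethylhex-4-en-1-yl]oxy}(tert-butyl)dimethylsilane | C[C@H](CCO[Si](C)(C)C(C)(C)C)/C(C)=C(\C)Br | intermediate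
25 | [(2Z,4R)-6-(TBS-oxy)-3,4-dimethylhex-2-en-2-yl]lithium (lithium trans to the stereogenic carbon) | [Li]/C(C)=C(\C)[C@H](C)CCO[Si](C)(C)C(C)(C)C | intermediate
26 | (1R,2S)-3-bromo-1-[(2E,4R)-6-(TBS-oxy)-3,4-dimethylhex-2-en-2-yl]-2-ethenyl-4-[(1R,4S)-OBM]-2-[(trimethylsilyl)oxy]cyclopent-3-en-1-ol | C[Si](C)(C)O[C@]1(C=C)C(Br)=C(C[C@]23CC[C@H](O2)C(C)(C)C3)C[C@@]1(O)/C(C)=C(\C)[C@H](C)CCO[Si](C)(C)C(C)(C)C | intermediate
27 | (1R,2S)-3-bromo-1-[(2E,4R)-6-(TBS-oxy)-3,4-dimethylhex-2-en-2-yl]-2-ethenyl-4-[(1R,4S)-OBM]cyclopent-3-ene-1,2-diol (cis-diol) | O[C@]1(C=C)C(Br)=C(C[C@]23CC[C@H](O2)C(C)(C)C3)C[C@@]1(O)/C(C)=C(\C)[C@H](C)CCO[Si](C)(C)C(C)(C)C | intermediate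
28 | dipotassium bis-enolate of the nine-membered ring (3-bromo-4-[(1R,4S)-OBM]-7,8-dimethyl-8-[(2R)-4-(TBS-oxy)butan-2-yl]cyclonona-1,3,6-triene-2,6-diolate, ring carbons cis across all three double bonds, quaternary carbon S) | [K+].[K+].[O-]/C1=C/C[C@@](C)([C@H](C)CCO[Si](C)(C)C(C)(C)C)/C(C)=C([O-])\C/C(C[C@]23CC[C@H](O2)C(C)(C)C3)=C1/Br | intermediate
29 | potassium enolate of the nine-membered keto enone (C3 protonated form of 28) | [K+].O=C1CC[C@@](C)([C@H](C)CCO[Si](C)(C)C(C)(C)C)/C(C)=C([O-])\C/C(C[C@]23CC[C@H](O2)C(C)(C)C3)=C1/Br | intermediate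
30 | (1S,3aS,7aS)-4-bromo-1-[(2R)-4-(TBS-oxy)butan-2-yl]-5-[(1R,4S)-OBM]-3a-hydroxy-1,7a-dimethyl-1,2,3,3a,6,7a-hexahydro-7H-inden-7-one | C[C@H](CCO[Si](C)(C)C(C)(C)C)[C@]1(C)CC[C@@]2(O)C(Br)=C(C[C@]34CC[C@H](O3)C(C)(C)C4)CC(=O)[C@]21C | intermediate
31 | (1S,3aS,7R,7aR)-4-bromo-1-[(2R)-4-(TBS-oxy)butan-2-yl]-5-[(1R,4S)-OBM]-1,7a-dimethyl-1,2,3,6,7,7a-hexahydro-3aH-indene-3a,7-diol | C[C@H](CCO[Si](C)(C)C(C)(C)C)[C@]1(C)CC[C@@]2(O)C(Br)=C(C[C@]34CC[C@H](O3)C(C)(C)C4)C[C@@H](O)[C@]21C | intermediate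
32 | (1S,3aS,7R,7aR)-4-bromo-1-[(2R)-4-(TBS-oxy)butan-2-yl]-5-[(1R,4S)-OBM]-1,7a-dimethyl-7-(TES-oxy)-1,2,3,6,7,7a-hexahydro-3aH-inden-3a-ol | C[C@H](CCO[Si](C)(C)C(C)(C)C)[C@]1(C)CC[C@@]2(O)C(Br)=C(C[C@]34CC[C@H](O3)C(C)(C)C4)C[C@@H](O[Si](CC)(CC)CC)[C@]21C | intermediate
33 | triethylammonium salt of the 3a-O-[N-(methoxycarbonyl)sulfamate] of 32 | C[C@H](CCO[Si](C)(C)C(C)(C)C)[C@]1(C)CC[C@@]2(OS(=O)(=O)[N-]C(=O)OC)C(Br)=C(C[C@]34CC[C@H](O3)C(C)(C)C4)C[C@@H](O[Si](CC)(CC)CC)[C@]21C.CC[NH+](CC)CC | intermediate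
34 | {[(1S,7R,7aS)-4-bromo-1-[(2R)-4-(TBS-oxy)butan-2-yl]-5-[(1R,4S)-OBM]-1,7a-dimethyl-2,6,7,7a-tetrahydro-1H-inden-7-yl]oxy}triethylsilane | C[C@H](CCO[Si](C)(C)C(C)(C)C)[C@]1(C)CC=C2C(Br)=C(C[C@]34CC[C@H](O3)C(C)(C)C4)C[C@@H](O[Si](CC)(CC)CC)[C@]21C | intermediate
35 | (1S,7R,7aS)-1-[(2R)-4-(TBS-oxy)butan-2-yl]-5-[(1S,4S)-OBM]-1,7a-dimethyl-7-(TES-oxy)-2,6,7,7a-tetrahydro-1H-indene-4-carboxylic acid | C[C@H](CCO[Si](C)(C)C(C)(C)C)[C@]1(C)CC=C2C(C(=O)O)=C(C[C@]34CC[C@H](O3)C(C)(C)C4)C[C@@H](O[Si](CC)(CC)CC)[C@]21C | intermediate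
36 | (1S,7R,7aS)-7-hydroxy-1-[(2R)-4-hydroxybutan-2-yl]-5-[(1S,4S)-OBM]-1,7a-dimethyl-2,6,7,7a-tetrahydro-1H-indene-4-carboxylic acid | C[C@H](CCO)[C@]1(C)CC=C2C(C(=O)O)=C(C[C@]34CC[C@H](O3)C(C)(C)C4)C[C@@H](O)[C@]21C | intermediate
37 | (1S,7R,7aS)-7-hydroxy-5-[(1S,4S)-OBM]-1,7a-dimethyl-1-[(2R)-4-oxobutan-2-yl]-2,6,7,7a-tetrahydro-1H-indene-4-carboxylic acid | C[C@H](CC=O)[C@]1(C)CC=C2C(C(=O)O)=C(C[C@]34CC[C@H](O3)C(C)(C)C4)C[C@@H](O)[C@]21C | intermediate
38 | (3R)-3-[(1S,7R,7aS)-4-carboxy-5-[(1S,4S)-OBM]-7-hydroxy-1,7a-dimethyl-2,6,7,7a-tetrahydro-1H-inden-1-yl]butanoic acid | C[C@H](CC(=O)O)[C@]1(C)CC=C2C(C(=O)O)=C(C[C@]34CC[C@H](O3)C(C)(C)C4)C[C@@H](O)[C@]21C | target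

**Totals:** 24 steps. Longest linear sequence: 19 steps (steps 1–11, then 17–24); the alkenyl bromide branch (steps 12–16) joins at step 17.

**Steps most likely to fail**

Step 18. Proton transfer inside keto enolate 29 (from the doubly activated C6 methylene, or onto C7a) may outrun the transannular aldol, so that the aldol condensation of the C3 enolate with the C7 ketone takes over. The fallback sets out from 27 and fixes the two roles with silicon. Bis-enolate 28 is generated as in step 18 and trapped with Me3SiCl/Et3N at −78 °C to give the nine-membered bis(trimethylsilyl enol ether) F1. MeLi (1.0 equiv, THF, −20 °C) then cleaves the less hindered, trisubstituted dienyl silyl ether, and AcOH at −78 °C protonates C3 to give the keto silyl enol ether F2. TiCl4 (CH2Cl2, −78 °C) effects a transannular Mukaiyama aldol that can only join C7a to C3a, and aqueous work-up returns the route to 30.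

Step 17. The fully substituted alkenyllithium may enolise 16 at its allylic methylene or fail to reach the hindered carbonyl. The fallback sets out from 22 and builds the alkene after a slim alkynyl nucleophile has made the carbinol. Ozonolysis of 22 (O3, CH2Cl2/MeOH, −78 °C; PPh3) gives the methyl ketone F3. Its kinetic enol phosphate (LiN(CHMe2)2, ClP(O)(OEt)2; then LiN(CHMe2)2) is eliminated to the terminal alkyne F4. The lithium acetylide of F4 (n-BuLi, LaCl3·2LiCl, THF, −78 °C) adds to 16 anti to the silyloxy group to give the propargylic alcohol F5. Hydroxyl-directed anti-carbomagnesiation (MeMgBr, CuI cat., THF) places methyl on the proximal alkyne carbon and magnesium on the distal carbon cis to the carbinol; methylation of this chelated alkenylmagnesium (MeI) with retention gives the (E)-alkene and returns the route to 26, which is desilylated to 27 as in step 17.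

Step 8. The epoxidation may be poorly face-selective, or the cyclopentadienyl silyl ether 11 may isomerise by hydrogen shift or dimerise before it is oxidised. The fallback sets out from 9, oxidises the enolate directly and resolves the carbinol. LiN(SiMe3)2 (THF, −78 °C) followed by racemic 2-(phenylsulfonyl)-3-phenyloxaziridine should convert 9 to 13 together with its (5R)-epimer F6. Because the oxabicycle is enantiopure the two are diastereomers, and lipase-catalysed acylation (Amano lipase PS, vinyl acetate, t-BuOMe) is expected to convert the (5R)-carbinol to the acetate F7 and leave 13, which is separated by chromatography and rejoins the route.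

**Further compounds**
F1 | step 18 | nine-membered bis(trimethylsilyl enol ether) (O,O'-bis-TMS derivative of 28) | C[Si](C)(C)O/C1=C/C[C@@](C)([C@H](C)CCO[Si](C)(C)C(C)(C)C)/C(C)=C(O[Si](C)(C)C)\C/C(C[C@]23CC[C@H](O2)C(C)(C)C3)=C1/Br
F2 | step 18 | nine-membered keto silyl enol ether (C3a ketone, C7 trimethylsilyl enol ether) | O=C1CC[C@@](C)([C@H](C)CCO[Si](C)(C)C(C)(C)C)/C(C)=C(O[Si](C)(C)C)\C/C(C[C@]23CC[C@H](O2)C(C)(C)C3)=C1/Br
F3 | step 17 | (3R)-5-(TBS-oxy)-3-methylpentan-2-one | CC(=O)[C@H](C)CCO[Si](C)(C)C(C)(C)C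
F4 | step 17 | tert-butyl(dimethyl){[(3R)-3-methylpent-4-yn-1-yl]oxy}silane | C#C[C@H](C)CCO[Si](C)(C)C(C)(C)C
F5 | step 17 | (1R,2S)-3-bromo-1-[(3R)-5-(TBS-oxy)-3-methylpent-1-yn-1-yl]-2-ethenyl-4-[(1R,4S)-OBM]-2-[(trimethylsilyl)oxy]cyclopent-3-en-1-ol | C[Si](C)(C)O[C@]1(C=C)C(Br)=C(C[C@]23CC[C@H](O2)C(C)(C)C3)C[C@@]1(O)C#C[C@H](C)CCO[Si](C)(C)C(C)(C)C
F6 | step 8 | (5R)-2-bromo-5-hydroxy-3-[(1R,4S)-OBM]cyclopent-2-en-1-one | O=C1C(Br)=C(C[C@]23CC[C@H](O2)C(C)(C)C3)C[C@H]1O
F7 | step 8 | (1R)-3-bromo-2-oxo-4-[(1R,4S)-OBM]cyclopent-3-en-1-yl acetate | O=C1C(Br)=C(C[C@]23CC[C@H](O2)C(C)(C)C3)C[C@H]1OC(C)=O
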